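## Analysis of the target

Compound 27 is a 2-arylbenzofuran. Ring A (C3a to C7a) carries a hydroxyl at C6 and a prenyl group at C7, and the furan carbon C2 is bonded to C1' of ring B. Ring B is a resorcinol with prenyl groups at C2' and C6', hydroxyls at C3' and C5' and hydrogen at C4'. It is symmetric about the C1'–C4' axis.

There is no stereocentre, and the three alkenes end in gem-dimethyl groups, so no configuration has to be set. The sensitive features are three prenyl groups, each ortho to a free phenol, and two electron-rich arenes. Acid closes the phenols onto the alkenes (chromans), hydrogen reduces the alkenes, and oxidants attack the arenes. The last steps must therefore be neutral or basic and non-reductive.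

The difficulty is ring B. C1' is flanked by two prenylated carbons, and prenylating a preformed 5-arylresorcinol would have to avoid the most nucleophilic site, C4', between the two oxygens. On ring A the prenyl group must go to C7 and not to C5.

The strategy rests on the pattern of ring B: C2', C1' and C6' carry carbon, C3' and C5' carry oxygen, and C4' carries hydrogen. A 2,3,4-trisubstituted cyclobutenone (through its vinylketene) and an oxygen-substituted acetylene deliver exactly this pattern. The carbonyl carbon becomes C5', the three other ring carbons become C2', C1' and C6', and the alkyne supplies C3'(O) and C4'(H).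

## Retrosynthetic reasoning

**27 from 26.** The three phenols are uncovered last. In 26 the oxygens at C6 and C3' are triisopropylsilyl ethers and C5'–OH is already free, so one fluoride treatment gives 27 without acid, hydrogen or Lewis acid.

**26 from 16 and 21.** Ring B is taken apart at C4'–C5' and C2'–C3', which removes the two-carbon unit C3'–C4' as silyl ynol ether 21 and leaves cyclobutenone 16. The cut is made here because every substituent of ring B is then fixed by connectivity. C5' is the old carbonyl carbon, C2' and C6' already carry their prenyl groups, C1' already carries the benzofuran, and the polarity of 21 puts its CH carbon between the two oxygens. No hindered arene has to be prenylated and no blocking group is needed. The forward reaction must open 16, add 21 to the ketene, reopen and close C5'–C6'.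

**21 from 17.** The C–O–Si unit of 21 is traced to a lithium ynolate, silylated on oxygen. The ynolate comes from dibromo ester 17 by two bromine–lithium exchanges and loss of ethoxide.

**16 from 7 and 13.** The C2–C1' bond is cut between a 2-lithiobenzofuran and the vinylogous ester 13. Addition of the aryllithium to 13 and acid work-up replaces the ethoxy group by the aryl group with transposition of the enone. Because 13 carries the same prenyl group at its 2- and 4-positions, 1,2-addition and 1,4-addition end in the same compound 16. Building the four-membered ring on the benzofuran by an alkyne cycloaddition was set aside. It would need C2 halogenation, alkynylation and propargylic prenylation first, and would then expose three trisubstituted alkenes and benzofuran C3 to a strongly electrophilic ketene equivalent.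

**13 from 11.** The symmetry of ring B is used here. 13 is the known thermal "dimer" of a 1-ethoxyalkyne: one molecule of 11 loses ethene to give ketene 12, which adds to a second molecule of 11. Both prenyl arms of ring B and all four carbons of the cyclobutenone therefore come from one compound.

**11 from 8 and 9.** The propargylic C–C bond is cut to the acetylide of 8 and the primary allylic bromide 9.

**7 from 6, 4, 3, 1 and 2.** The silyl ether 7 comes from phenol 6. The C7–CH2 bond of 6 is cut by an aromatic Claisen transform to the 1,1-dimethylallyl ether 4, so that allylic inversion gives the linear prenyl group. 4 comes from propargyl ether 3 by semi-hydrogenation, and 3 from phenol 1 and chloride 2.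

## Alternatives that were turned down

**Alternative 1: three prenyl groups by a triple aromatic Claisen rearrangement.**
- Disconnection: the bonds C7–CH2, C2'–CH2 and C6'–CH2 are cut together, returning the prenyl groups to oxygen as 1,1-dimethylallyl ethers on a 4'-bromo triphenol, the tris-ether A1.
- Key step: heating A1 drives three [3,3] shifts with allyl inversion and gives bromo triphenol A2; the bromine is then removed reductively.
- For: the unprenylated 2-arylbenzofuran core is reachable in a few steps by alkyne coupling and cyclisation. All three prenyl groups come from one reagent in one operation. No strained ring or ynol ether is needed. On step count and ease of the precursor this is stronger than the chosen route.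
- Against:
  - Three independent rearrangements must each be regioselective, and losses multiply.
  - On ring A only bond fixation separates C7 from C5. Step 3 of the chosen route has the same dependence, but tests it at the start on a small compound.
  - On ring B each ether must deliver into a carbon next to the benzofuranyl group. The other terminus, C4', carries bromine, and attack there gives a blocked bromodienone that can only go on by para shift, loss of bromine or cleavage.
  - Three tertiary ethers must be made and semi-hydrogenated next to an aryl bromide.
  - A2 is formed hot with three ortho-prenyl phenols, and bromine must then be removed beside three alkenes.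
- Comparison: the chosen strategy offers positional certainty on ring B without a blocking group.

**Alternative 2: anodic closure of a hydroxystilbene.**
- Disconnection: O1–C2 is cut, opening the furan to the (E)-2-hydroxystilbene A3, the biogenetic precursor type.
- Key step: controlled-potential oxidation of A3 at carbon with a hindered pyridine base removes two electrons and two protons. The C7a hydroxyl adds to C2 and the furan aromatises to the tris-MOM ether A4.
- For: rings A and B are joined late by an olefination, and the oxidation needs no reagent. On convergence it is at least equal to the chosen route.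
- Against:
  - Ring B, with both prenyl groups and both oxygens, must already exist in the olefination partner, so the hard ring is still made by arene functionalisation.
  - The C7 prenyl alkene sits ortho to the same hydroxyl and can capture the oxidised phenol to give a chroman or dihydrofuran.
  - The three trisubstituted alkenes and the trioxygenated ring B are oxidised in a similar potential window.
  - A4 needs acid to lose three MOM groups next to three prenyl groups.
- Comparison: the chosen strategy builds ring B from non-aromatic pieces and ends with fluoride only.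

**Alternative 3: carbene complex and dienyne build ring A.**
- Disconnection: ring A is cut at C2–C3, C3a–C7a and C7–C7a, with C7a and its oxygen coming from CO.
- Key step: heating the complex (CO)5Cr=C(OMe)Ar A5 (Ar is ring B) with the terminal dienyne A6 causes alkyne insertion, CO insertion and six-electron closure of the dienylketene to phenol A7. Acid then closes the furan with loss of methanol.
- For: the logic is the same as in the chosen route (a ring from acyclic pieces, substituents fixed by connectivity). It places the C7 prenyl group unambiguously, which is stronger than the Claisen step of the chosen route.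
- Against:
  - It builds the easier ring. Ring B must still be made by arene chemistry and then turned into a hindered aryllithium for A5.
  - The carbene carbon of A5 sits between two ortho prenyl alkenes placed for intramolecular cyclopropanation.
  - Chromium is used stoichiometrically.
  - The (Z)-dienyne silyl enol ether A6 is labile and needs several steps.
  - Furan closure and MOM removal both need acid.
- Comparison: the chosen strategy applies the connectivity argument to ring B, where it is needed most, and accepts a Claisen step on ring A.

Key step: step 9

## Route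

Remark on the chemistry: 1, 2, 8 (as its solution in hexanes), 9 and 17 are taken as purchasable. The stereocentres of 5, 13, 15, 16, 23 and 25 form as racemates and all vanish before 26, so no stereocontrol is needed. In names below, ArT stands for the 7-(3-methylbut-2-en-1-yl)-6-[(triisopropylsilyl)oxy]-1-benzofuran-2-yl group.

Step 1
Reactants: 1 benzofuran-6-ol; 2 3-chloro-3-methylbut-1-yne
Product: 3 6-[(2-methylbut-3-yn-2-yl)oxy]-1-benzofuran
Conditions: DBU, CuCl2·2H2O (cat.), MeCN, 0 °C
Reagents that add atoms: none
Why: Copper-catalysed O-alkylation of a phenol with a tertiary propargylic chloride, the standard entry to aryl 1,1-dimethylpropargyl ethers; the mild base and low temperature leave the benzofuran untouched.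

Step 2
Reactants: 3 6-[(2-methylbut-3-yn-2-yl)oxy]-1-benzofuran
Product: 4 6-[(2-methylbut-3-en-2-yl)oxy]-1-benzofuran
Conditions: H2 (1 atm), Pd/CaCO3 poisoned with Pb(OAc)2, quinoline, EtOAc, rt
Reagents that add atoms: none
Why: Lindlar semi-hydrogenation stops at the terminal alkene and does not reduce the furan double bond; the alkene is needed because the propargyl ether itself would close to a chromene on heating.

Step 3
Reactants: 4 6-[(2-methylbut-3-en-2-yl)oxy]-1-benzofuran
Product: 6 7-(3-methylbut-2-en-1-yl)-1-benzofuran-6-ol, via 7-prenyl-7H-benzofuran-6-one 5 (not isolated)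
Conditions: PhNEt2, 120 °C
Reagents that add atoms: none
Why: Aromatic Claisen rearrangement; the [3,3] shift inverts the 1,1-dimethylallyl group to a linear prenyl group and should go to C7 because the C6–C7 bond of a benzofuran has the higher double-bond character (as in 2-naphthyl allyl ethers); dienone 5 enolises to the phenol, and the amine solvent suppresses acid-induced chroman formation.

Step 4
Reactants: 6 7-(3-methylbut-2-en-1-yl)-1-benzofuran-6-ol
Product: 7 triisopropyl{[7-(3-methylbut-2-en-1-yl)-1-benzofuran-6-yl]oxy}silane
Conditions: iPr3SiCl, imidazole, DMF, rt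
Reagents that add atoms: triisopropylsilyl chloride, CC(C)[Si](Cl)(C(C)C)C(C)C
Why: Standard silylation of a phenol; the bulky silyl ether survives butyllithium and heating and is removed by fluoride at the end.

Step 5
Reactants: 8 ethoxyacetylene; 9 prenyl bromide (1-bromo-3-methylbut-2-ene)
Product: 11 1-ethoxy-5-methylhex-4-en-1-yne, via lithium ethoxyacetylide 10 (not isolated)
Conditions: n-BuLi, THF, −78 °C; then 9, DMPU, −78 °C → rt
Reagents that add atoms: none
Why: Deprotonation of the terminal ynol ether and SN2 alkylation of the acetylide by the primary allylic bromide in a dipolar cosolvent; attack at the unhindered CH2 terminus keeps the prenyl unit linear.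

Step 6
Reactants: 11 1-ethoxy-5-methylhex-4-en-1-yne (two molecules)
Product: 13 3-ethoxy-2,4-bis(3-methylbut-2-en-1-yl)cyclobut-2-en-1-one (racemic), via prenylketene 12 (not isolated)
Conditions: xylene, 120 °C, N2 sweep
Reagents that add atoms: none
Why: Known thermal behaviour of 1-ethoxyalkynes: a retro-ene reaction expels ethene and gives the aldoketene 12, which is formed slowly in an excess of the nucleophilic ynol ether and adds to it by polar [2+2] cycloaddition (ketene carbonyl carbon to the alkyl-bearing alkyne carbon) to give the 3-ethoxy-2,4-dialkylcyclobutenone; the C4 centre is racemic and is lost later.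

Step 7
Reactants: 7 triisopropyl{[7-(3-methylbut-2-en-1-yl)-1-benzofuran-6-yl]oxy}silane; 13 3-ethoxy-2,4-bis(3-methylbut-2-en-1-yl)cyclobut-2-en-1-one
Product: 16 3-ArT-2,4-bis(3-methylbut-2-en-1-yl)cyclobut-2-en-1-one (racemic), via 2-lithiobenzofuran 14 (not isolated), via lithium cyclobutenolate adduct 15 (not isolated)
Conditions: 7, n-BuLi, THF, −78 °C; 13, −78 °C; then 1 M HCl, 0 °C
Reagents that add atoms: water, O
Why: Benzofuran C2–H is the kinetically most acidic site and is lithiated cleanly; the aryllithium adds to the carbonyl of the vinylogous ester (enolisation would give a cyclobutadiene-type enolate and does not compete), and mild acid ionises the tertiary allylic alcohol, water adds at the ethoxy-bearing carbon and ethanol is lost, the standard route to 3-substituted cyclobutenones; because 13 has the same group at C2 and C4, conjugate addition–elimination would give the same product.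

Step 8
Reactants: 17 ethyl dibromoacetate
Product: 21 (ethynyloxy)triisopropylsilane, via lithium bromo enolate 18 (not isolated), via dilithio ester dianion 19 (not isolated), via lithium ethynolate 20 (not isolated)
Conditions: t-BuLi (4 equiv), THF, −78 → 0 °C; iPr3SiCl, −78 °C → rt
Reagents that add atoms: triisopropylsilyl chloride, CC(C)[Si](Cl)(C(C)C)C(C)C
Why: Two successive bromine–lithium exchanges give the ester dianion 19, which expels ethoxide on warming to the ynolate 20 (the dibromo-ester route to lithium ynolates); the bulky silyl chloride then silylates the ynolate on oxygen, as in the known preparation of triisopropylsilyl ynol ethers, here applied to the parent member.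

Step 9
Reactants: 16 3-ArT-2,4-bis(3-methylbut-2-en-1-yl)cyclobut-2-en-1-one; 21 (ethynyloxy)triisopropylsilane
Product: 26 3-ArT-2,4-bis(3-methylbut-2-en-1-yl)-5-[(triisopropylsilyl)oxy]phenol, via vinylketene 22 (not isolated), via 4-vinylcyclobutenone 23 (not isolated), via dienylketene 24 (not isolated), via cyclohexadienone 25 (not isolated)
Conditions: 21 (3 equiv), PhMe, 80 → 110 °C, sealed tube
Reagents that add atoms: none
Why: On heating, 16 opens by conrotatory four-electron cleavage of the C5'–C6' bond, the C6' prenyl group turning outward, to give vinylketene 22. The electron-rich alkyne 21 adds across the ketene C=C in a polar [2+2] cycloaddition in which its CH carbon (C4') bonds to the ketene carbonyl carbon C5' and its oxygenated carbon (C3') to C2', giving 23. 23 reopens reversibly to dienylketene 24, whose reactive geometry closes the C5'–C6' bond by six-electron disrotatory electrocyclisation to dienone 25, and enolisation gives phenol 26. The closest known reaction is the Danheiser benzannulation of cyclobutenones with alkoxy- and trialkylsilyloxyalkynes, which gives resorcinol monoethers. Ring B is thus closed as a six-membered carbocycle by electrocyclisation and no stereocentre remains, the centres of 23 and 25 being transient. The step needs regioselectivity in the [2+2] addition, which the polarisation of the ynol ether secures and which puts C4'–H between the two oxygens. It also needs chemoselectivity for 21 over the three prenyl alkenes: unactivated trisubstituted alkenes do not add ketenes intermolecularly at this temperature, the prenyl tethers are too short for internal [2+2] addition, and the benzofuran on C1' cannot act as a terminus of a six-electron closure. The excess of 21 is meant to outrun acylation of the product phenol by 22.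

Step 10
Reactants: 26 3-ArT-2,4-bis(3-methylbut-2-en-1-yl)-5-[(triisopropylsilyl)oxy]phenol
Product: 27 5-[6-hydroxy-7-(3-methylbut-2-en-1-yl)-1-benzofuran-2-yl]-4,6-bis(3-methylbut-2-en-1-yl)benzene-1,3-diol
Conditions: Bu4NF, AcOH, THF, 0 °C → rt
Reagents that add atoms: none
Why: Fluoride cleaves both aryl silyl ethers; buffering with acetic acid keeps the electron-rich phenoxides from oxidising, and nothing in the step can touch the prenyl groups.

## Compound list

1 | benzofuran-6-ol | Oc1ccc2ccoc2c1 | starting material
2 | 3-chloro-3-methylbut-1-yne | C#CC(C)(C)Cl | starting material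
3 | 6-[(2-methylbut-3-yn-2-yl)oxy]-1-benzofuran | C#CC(C)(C)Oc1ccc2ccoc2c1 | intermediate
4 | 6-[(2-methylbut-3-en-2-yl)oxy]-1-benzofuran | C=CC(C)(C)Oc1ccc2ccoc2c1 | intermediate
5 | 7-(3-methylbut-2-en-1-yl)-1-benzofuran-6(7H)-one (racemic, not isolated) | CC(C)=CCC1C(=O)C=CC2=C1OC=C2 | intermediate
6 | 7-(3-methylbut-2-en-1-yl)-1-benzofuran-6-ol | CC(C)=CCc1c(O)ccc2ccoc12 | intermediate
7 | triisopropyl{[7-(3-methylbut-2-en-1-yl)-1-benzofuran-6-yl]oxy}silane | CC(C)=CCc1c(O[Si](C(C)C)(C(C)C)C(C)C)ccc2ccoc12 | intermediate
8 | ethoxyacetylene (ethoxyethyne) | CCOC#C | starting material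
9 | prenyl bromide (1-bromo-3-methylbut-2-ene) | CC(C)=CCBr | starting material
10 | lithium ethoxyacetylide (not isolated) | CCOC#C[Li] | intermediate
11 | 1-ethoxy-5-methylhex-4-en-1-yne | CCOC#CCC=C(C)C | intermediate
12 | prenylketene, 5-methylhexa-1,4-dien-1-one (not isolated) | CC(C)=CCC=C=O | intermediate
13 | 3-ethoxy-2,4-bis(3-methylbut-2-en-1-yl)cyclobut-2-en-1-one (racemic) | CCOC1=C(CC=C(C)C)C(=O)C1CC=C(C)C | intermediate
14 | {7-(3-methylbut-2-en-1-yl)-6-[(triisopropylsilyl)oxy]-1-benzofuran-2-yl}lithium (not isolated) | [Li]c1cc2ccc(O[Si](C(C)C)(C(C)C)C(C)C)c(CC=C(C)C)c2o1 | intermediate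
15 | lithium 1-ArT-3-ethoxy-2,4-bis(3-methylbut-2-en-1-yl)cyclobut-2-en-1-olate (diastereomer mixture, not isolated) | CCOC1=C(CC=C(C)C)C(O[Li])(c2cc3ccc(O[Si](C(C)C)(C(C)C)C(C)C)c(CC=C(C)C)c3o2)C1CC=C(C)C | intermediate
16 | 3-ArT-2,4-bis(3-methylbut-2-en-1-yl)cyclobut-2-en-1-one (racemic) | O=C1C(CC=C(C)C)C(c2cc3ccc(O[Si](C(C)C)(C(C)C)C(C)C)c(CC=C(C)C)c3o2)=C1CC=C(C)C | intermediate
17 | ethyl dibromoacetate | CCOC(=O)C(Br)Br | starting material
18 | lithium enolate of ethyl bromoacetate (not isolated) | CCOC(O[Li])=CBr | intermediate
19 | lithium 1-ethoxy-2-lithioethen-1-olate, the ester dianion (not isolated) | CCOC(O[Li])=C[Li] | intermediate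
20 | lithium ethynolate (not isolated) | [Li]OC#C | intermediate
21 | (ethynyloxy)triisopropylsilane | C#CO[Si](C(C)C)(C(C)C)C(C)C | intermediate
22 | (3Z)-3-ArT-7-methyl-2-(3-methylbut-2-en-1-yl)octa-1,3,6-trien-1-one, the vinylketene (not isolated) | O=C=C(CC=C(C)C)/C(=C/CC=C(C)C)c1cc2ccc(O[Si](C(C)C)(C(C)C)C(C)C)c(CC=C(C)C)c2o1 | intermediate
23 | 4-[(1Z)-1-ArT-5-methylhexa-1,4-dien-1-yl]-4-(3-methylbut-2-en-1-yl)-3-[(triisopropylsilyl)oxy]cyclobut-2-en-1-one (racemic, not isolated) | O=C1C=C(O[Si](C(C)C)(C(C)C)C(C)C)C1(CC=C(C)C)/C(=C/CC=C(C)C)c1cc2ccc(O[Si](C(C)C)(C(C)C)C(C)C)c(CC=C(C)C)c2o1 | intermediate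
24 | (3E,5Z)-5-ArT-9-methyl-4-(3-methylbut-2-en-1-yl)-3-[(triisopropylsilyl)oxy]deca-1,3,5,8-tetraen-1-one, the dienylketene (not isolated) | O=C=C/C(O[Si](C(C)C)(C(C)C)C(C)C)=C(CC=C(C)C)\C(=C\CC=C(C)C)c1cc2ccc(O[Si](C(C)C)(C(C)C)C(C)C)c(CC=C(C)C)c2o1 | intermediate
25 | 5-ArT-4,6-bis(3-methylbut-2-en-1-yl)-3-[(triisopropylsilyl)oxy]cyclohexa-2,4-dien-1-one (racemic, not isolated) | O=C1C=C(O[Si](C(C)C)(C(C)C)C(C)C)C(CC=C(C)C)=C(c2cc3ccc(O[Si](C(C)C)(C(C)C)C(C)C)c(CC=C(C)C)c3o2)C1CC=C(C)C | intermediate
26 | 3-ArT-2,4-bis(3-methylbut-2-en-1-yl)-5-[(triisopropylsilyl)oxy]phenol | CC(C)=CCc1c(O)cc(O[Si](C(C)C)(C(C)C)C(C)C)c(CC=C(C)C)c1-c1cc2ccc(O[Si](C(C)C)(C(C)C)C(C)C)c(CC=C(C)C)c2o1 | intermediate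
27 | 5-[6-hydroxy-7-(3-methylbut-2-en-1-yl)-1-benzofuran-2-yl]-4,6-bis(3-methylbut-2-en-1-yl)benzene-1,3-diol | CC(C)=CCc1c(O)cc(O)c(CC=C(C)C)c1-c1cc2ccc(O)c(CC=C(C)C)c2o1 | target

## Step count and risk

Total step count: 10. Longest linear sequence: 7 steps (steps 1, 2, 3, 4, 7, 9, 10).

**Step 9 (key step).** The most likely failure is loss of the silyl ynol ether 21, by migration of silicon from oxygen to carbon or by oligomerisation, before 16 has opened, since the opening needs roughly 80 to 110 °C. A second loss is acylation of the product phenol by ketene 22. The fallback takes ketene generation out of the hot stage. It sets out from 16, which is heated alone in wet dioxane so that 22 is trapped by water as the β,γ-unsaturated acid (3Z)-3-ArT-7-methyl-2-(3-methylbut-2-en-1-yl)octa-3,6-dienoic acid F1. Oxalyl chloride turns this into the acid chloride (3Z)-3-ArT-7-methyl-2-(3-methylbut-2-en-1-yl)octa-3,6-dienoyl chloride F2. Et3N then removes HCl from F2 at room temperature in the presence of 21, so that the ketene and the ynol ether meet cold. The fallback comes back to the route at 23, which is then warmed, free of 21, to 26.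

**Step 8.** The most likely failure is silylation of the ynolate on carbon instead of oxygen, or its further metalation, because the parent ynolate carries only hydrogen on carbon and the steric bias for oxygen is smaller than in the substituted cases. The fallback forms the O–Si bond before the triple bond. It sets out from 17, which is reduced with iBu2AlH at −78 °C to dibromoacetaldehyde F3. This is converted with iPr3SiOTf and Et3N into the silyl enol ether [(2,2-dibromoethenyl)oxy]triisopropylsilane F4. Treatment of F4 with n-BuLi (2 equiv) at −78 °C, in the manner of the second stage of a Corey–Fuchs alkyne synthesis (bromine–lithium exchange, loss of bromide, 1,2-hydrogen shift), followed by cold protonation, comes back to the route at 21.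

**Step 6.** The most likely failure is over-reaction: at the temperature needed for the retro-ene step the product cyclobutenone may itself open and consume more 11, and some ketene may dimerise. The fallback makes the ketene at room temperature from a different precursor. It sets out from 11, which is stirred with Et3N while 5-methylhex-4-enoyl chloride F6 is added slowly. F6 is made with oxalyl chloride from purchased 5-methylhex-4-enoic acid F5. Dehydrochlorination of F6 gives 12, which adds to 11, and the fallback comes back to the route at 13.

**Step 3.** The most likely failure is poor regioselectivity between C7 and C5 in the sigmatropic shift, together with ionisation of the tertiary allyl ether back to phenol 1. The fallback fixes C7 by directed metalation. It sets out from 1, which is protected with chloromethyl methyl ether and iPr2NEt as 6-(methoxymethoxy)-1-benzofuran F7. C2 is blocked by n-BuLi and Me3SiCl to give [6-(methoxymethoxy)-1-benzofuran-2-yl]trimethylsilane F8. s-BuLi with TMEDA lithiates C7, the position between the acetal oxygen and O1. CuBr·SMe2 and 9 then give [6-(methoxymethoxy)-7-(3-methylbut-2-en-1-yl)-1-benzofuran-2-yl]trimethylsilane F9. Bu4NF removes the C2 silyl group to give 6-(methoxymethoxy)-7-(3-methylbut-2-en-1-yl)-1-benzofuran F10, and brief treatment with HCl in MeOH comes back to the route at 6.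

## Further compounds

F1 | step 9 | (3Z)-3-ArT-7-methyl-2-(3-methylbut-2-en-1-yl)octa-3,6-dienoic acid (racemic) | OC(=O)C(CC=C(C)C)/C(=C/CC=C(C)C)c1cc2ccc(O[Si](C(C)C)(C(C)C)C(C)C)c(CC=C(C)C)c2o1
F2 | step 9 | (3Z)-3-ArT-7-methyl-2-(3-methylbut-2-en-1-yl)octa-3,6-dienoyl chloride (racemic) | ClC(=O)C(CC=C(C)C)/C(=C/CC=C(C)C)c1cc2ccc(O[Si](C(C)C)(C(C)C)C(C)C)c(CC=C(C)C)c2o1
F3 | step 8 | dibromoacetaldehyde | O=CC(Br)Br
F4 | step 8 | [(2,2-dibromoethenyl)oxy]triisopropylsilane | BrC(Br)=CO[Si](C(C)C)(C(C)C)C(C)C
F5 | step 6 | 5-methylhex-4-enoic acid | CC(C)=CCCC(=O)O
F6 | step 6 | 5-methylhex-4-enoyl chloride | CC(C)=CCCC(=O)Cl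
F7 | step 3 | 6-(methoxymethoxy)-1-benzofuran | COCOc1ccc2ccoc2c1
F8 | step 3 | [6-(methoxymethoxy)-1-benzofuran-2-yl]trimethylsilane | COCOc1ccc2cc([Si](C)(C)C)oc2c1
F9 | step 3 | [6-(methoxymethoxy)-7-(3-methylbut-2-en-1-yl)-1-benzofuran-2-yl]trimethylsilane | COCOc1ccc2cc([Si](C)(C)C)oc2c1CC=C(C)C
F10 | step 3 | 6-(methoxymethoxy)-7-(3-methylbut-2-en-1-yl)-1-benzofuran | COCOc1ccc2ccoc2c1CC=C(C)C
A1 | alternative 1 | 2-{4-bromo-3,5-bis[(2-methylbut-3-en-2-yl)oxy]phenyl}-6-[(2-methylbut-3-en-2-yl)oxy]-1-benzofuran | C=CC(C)(C)Oc1cc(cc(OC(C)(C)C=C)c1Br)-c1cc2ccc(OC(C)(C)C=C)cc2o1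
A2 | alternative 1 | 2-bromo-5-[6-hydroxy-7-(3-methylbut-2-en-1-yl)-1-benzofuran-2-yl]-4,6-bis(3-methylbut-2-en-1-yl)benzene-1,3-diol | CC(C)=CCc1c(O)c(Br)c(O)c(CC=C(C)C)c1-c1cc2ccc(O)c(CC=C(C)C)c2o1
A3 | alternative 2 | 6-[(E)-2-{3,5-bis(methoxymethoxy)-2,6-bis(3-methylbut-2-en-1-yl)phenyl}ethenyl]-3-(methoxymethoxy)-2-(3-methylbut-2-en-1-yl)phenol | COCOc1ccc(/C=C/c2c(CC=C(C)C)c(OCOC)cc(OCOC)c2CC=C(C)C)c(O)c1CC=C(C)C
A4 | alternative 2 | 2-[3,5-bis(methoxymethoxy)-2,6-bis(3-methylbut-2-en-1-yl)phenyl]-6-(methoxymethoxy)-7-(3-methylbut-2-en-1-yl)-1-benzofuran | CC(C)=CCc1c(OCOC)cc(OCOC)c(CC=C(C)C)c1-c1cc2ccc(OCOC)c(CC=C(C)C)c2o1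
A5 | alternative 3 | pentacarbonyl{[3,5-bis(methoxymethoxy)-2,6-bis(3-methylbut-2-en-1-yl)phenyl](methoxy)methylidene}chromium, (CO)5Cr=C(OMe)Ar | COC(=[Cr](=C=O)(=C=O)(=C=O)(=C=O)=C=O)c1c(CC=C(C)C)c(OCOC)cc(OCOC)c1CC=C(C)C
A6 | alternative 3 | tert-butyl(dimethyl){[(3Z)-9-methyldeca-3,5,8-trien-1-yn-5-yl]oxy}silane | C#C/C=C\C(O[Si](C)(C)C(C)(C)C)=CCC=C(C)C
A7 | alternative 3 | 6-{2-[3,5-bis(methoxymethoxy)-2,6-bis(3-methylbut-2-en-1-yl)phenyl]-2-methoxyethenyl}-3-{[tert-butyl(dimethyl)silyl]oxy}-2-(3-methylbut-2-en-1-yl)phenol (enol ether geometry undefined) | COC(=Cc1ccc(O[Si](C)(C)C(C)(C)C)c(CC=C(C)C)c1O)c1c(CC=C(C)C)c(OCOC)cc(OCOC)c1CC=C(C)C
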